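## Structural features

The target is a germacranolide: a ten-membered carbocycle (C1–C10) with two trisubstituted, ring-cis (Z) olefins. C1=C10 (C14 methyl on C10) is conjugated with the C9 ketone, and C4=C5 (C15 methyl on C4) is linked to it through C2–C3 as a 1,5-diene. A cis-fused α-methylene-γ-butyrolactone (O–C12(=O)–C11(=C13H2)) spans C6–C7, and C7 is a fully substituted carbinol. C6 (S, lactone oxygen), C7 (R, tertiary OH) and C8 (R, angelate) are contiguous between olefinic C5 and the C9 ketone. O7 and O8 are syn and O6 is anti to them, which is the L-lyxo pattern of a pentose whose C1 is C9 and whose C5 is C5. Fragile groups are the exo-methylene lactone (Michael acceptor), the C7-hydroxy/C9-keto aldol unit (retro-aldol), C8 next to the ketone (epimerisation), the angelate and the Z-enone (Z to E), and the 1,5-diene (transannular reactions). The real difficulty is to close the strained ten-membered ring with both olefins Z while the oxygenated triad with its quaternary C7 is carried. The key step exploits C4=C5: its two carbons (C5, the primary end of the sugar-derived C5–C9 chain, and C4, a secondary carbon of the C10–C4 chain) are first bridged by sulfur in an eleven-membered thiacycle, which is then contracted.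

## Logic of the disconnections

30 is cut at the C8–O acyl bond to 29. The angelate isomerises and is base-labile, so it goes on last. The forward step must acylate the secondary C8–OH beside the tertiary C7–OH without Z to E isomerisation.

29 goes back to 27 through 28: the C9 ketone becomes a silylated carbinol and the C7/C8 diol an acetonide. A C9 ketone would make C8 epimerisable and C7 retro-aldol-prone in all earlier basic steps. The forward steps need an oxidation that is selective for the allylic C9–OH.

27 is cut at the C12–O6 lactone bond and lowered in oxidation level to the 2-methylene-1,4-diol 25, which comes from the bis-PMB ether 24. The lactone cannot survive the base of the key step. The forward oxidation must take the primary allylic alcohol only and close onto O6, which is why O9 is silylated and O7/O8 are tied.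

24 is cut at C4=C5 and SO2 is inserted, giving the eleven-membered sulfone 21 (forward through 22 and 23). Ring closure thereby becomes C–S bond formation and the olefin geometry is set inside the ring. The forward step needs 1,3-elimination to beat β-elimination of the C6 oxygen and must give the Z olefin.

21 goes back through 20 and 19 to 17 by cutting both C–S bonds. Sulfide is the two-fold nucleophile, the terminal C5–C6 epoxide is the primary electrophile and the C4 chloride the secondary one. This opens the ring to an acyclic chain. The forward step needs regioselective epoxide opening at C5 and intramolecular closure under dilution.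

17 goes back through 16 to 14 and 10 by cutting C9–C10. A Z-vinyl metal adds to the aldehyde that is latent in the lactol 10, and the freed O6 alkoxide closes the epoxide on the C5 tosylate. The forward step must keep the Z geometry of the vinyl metal. The C9 configuration is immaterial.

10 goes back through 9, 8 and 7 to 4 and 6 by cutting C7–C11. The quaternary C7 is set by addition to a rigid bicyclic ulose. The forward addition must come from the face opposite the acetonide. Moving the acetonide from O1/O2 to O2/O3 then frees the aldehyde carbon.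

4 goes back through 3 and 2 to 1 by functional group changes only. C6 and C8 of the target are C4 and C2 of 1, unchanged.

14 goes back through 13 and 12 to 11 by cutting the C10=C1 olefin (iodo-olefination), which must be Z-selective. 6 comes from 5 by etherification.

## Other disconnections considered

Alternative 1: Cut C9–C10 of the ten-membered ring with both olefins already in place. The forward key step would be an intramolecular Nozaki–Hiyama–Kishi closure of the seco iodo-aldehyde A1 to the macrocyclic alcohol A2. This is the first plan that comes to mind. It requires the Z C4=C5 olefin to be made in open-chain form next to the C6 stereocentre, where nothing enforces Z. It also closes the strained ten-membered ring directly at an α-alkoxy aldehyde beside the quaternary C7. The chosen plan closes a less strained eleven-membered ring by C–S bonds and lets the ring set the C4=C5 geometry.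

Alternative 2: Cut the transannular C4–C9 bond, that is, make the ring by Grob fragmentation of the cis-fused decalin hydroxy mesylate A3 to the cyclodecadienone A4. The anti-periplanar C5–OMs would give the Z C4=C5 olefin and the enone in one stereospecific step. The drawback is that five contiguous oxygenated centres (C5 to C9) must be set on ring B relative to the angular methyl, including a trans C8/C9 diol and the cis ring fusion. The C7 oxygen is also 1,3 to the mesylate and could trigger a competing fragmentation of C6–C7. An enantioselective entry to the α-quaternary ring system is needed as well. Reading C6–C8 from a pentose needs fewer stereochemical bets.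

Alternative 3: Cut C6–C7 and C8–C9, that is, insert two carbons into an eight-membered ring. The dienone A5, from 1,5-dimethylcycloocta-1,5-diene, already holds C9, C10, C1–C6 and both Z olefins. Vinyl addition would give the carbinol A6, and an alkoxide-accelerated 1,3-allyl shift would give the cyclodecadienone A7. The [3,3] pathway competes with the 1,3-shift. A7 has three adjacent methylenes (C6–C8) with no stereochemical anchor for the triad, the series is racemic, and the commercial diene is an isomer mixture.

Key step: step 17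

Assumption: atoms are numbered as in germacranes. C9 (carbinol from step 12) and C4 (from racemic 11) are carried as epimer mixtures and left open in the SMILES, since both become sp2 (steps 17 and 21).

## Steps

Step 1
Reactants: 1 L-arabinose
Product: 2 5-O-TBDPS-L-arabinofuranose
Conditions: TBDPSCl, pyridine, 0 °C → rt
Reagents that add atoms: tert-butyl(chloro)diphenylsilane, CC(C)(C)[Si](Cl)(c1ccccc1)c1ccccc1
Why: Silylation of the primary hydroxyl, which exists only in the furanose form, locks the sugar as the furanose; no stereocentre is touched and the anomeric centre stays a mixture.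

Step 2
Reactants: 2 5-O-TBDPS-L-arabinofuranose
Product: 3 5-O-TBDPS-1,2-O-isopropylidene-β-L-arabinofuranose
Conditions: 2,2-dimethoxypropane, p-TsOH (cat.), acetone, rt
Reagents that add atoms: 2,2-dimethoxypropane, COC(C)(C)OC
Why: Acid-catalysed acetalisation; only O1/O2 can form a cis-fused dioxolane (O3 is trans to O2), which fixes C1 as the β-anomer and leaves the 3-OH free.

Step 3
Reactants: 3 5-O-TBDPS-1,2-O-isopropylidene-β-L-arabinofuranose
Product: 4 5-O-TBDPS-1,2-O-isopropylidene-β-L-threo-pentofuranos-3-ulose
Conditions: Dess–Martin periodinane, CH2Cl2, rt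
Reagents that add atoms: none
Why: Dess–Martin oxidation of the only free (secondary) alcohol under neutral conditions; C2 and C4 (later C8 and C6) are not epimerised.

Step 4
Reactants: 5 2-bromoprop-2-en-1-ol
Product: 6 2-bromoallyl 4-methoxybenzyl ether
Conditions: NaH, PMBCl, Bu4NI (cat.), THF, 0 °C → rt
Reagents that add atoms: 4-methoxybenzyl chloride, COc1ccc(CCl)cc1
Why: Williamson etherification; gives the C11–C13 unit with C12 as a protected alcohol and a vinyl bromide for lithiation.

Step 5
Reactants: 6 2-bromoallyl 4-methoxybenzyl ether; 4 3-ulose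
Product: 7 3-C-[3-(PMB-oxy)prop-1-en-2-yl]-5-O-TBDPS-1,2-O-isopropylidene-β-L-lyxofuranose
Conditions: 6, t-BuLi (2 equiv), Et2O, −78 °C; then 4, −78 °C; H2O
Reagents that add atoms: none
Why: Br–Li exchange, then 1,2-addition of the vinyllithium to the ketone. The 1,2-O-isopropylidene ring and the C4 side chain lie on the same face of the bicyclic ulose, so attack comes from the other face and the new tertiary OH is cis to O2 (L-lyxo). This sets C7 (R in the target) with the C11 branch in place.

Step 6
Reactants: 7 branched 5-O-TBDPS lyxofuranose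
Product: 8 3-C-[3-(PMB-oxy)prop-1-en-2-yl]-1,2-O-isopropylidene-β-L-lyxofuranose
Conditions: TBAF, THF, 0 °C → rt
Reagents that add atoms: none
Why: Fluoride desilylation; acetonide and PMB ether are inert to fluoride.

Step 7
Reactants: 8 3,5-diol
Product: 9 5-O-tosylate of 8
Conditions: TsCl, pyridine, CH2Cl2, 0 °C
Reagents that add atoms: p-toluenesulfonyl chloride, Cc1ccc(cc1)S(Cl)(=O)=O
Why: Sulfonylation of the primary alcohol; the tertiary 3-OH does not react under these conditions.

Step 8
Reactants: 9 1,2-O-isopropylidene 5-O-tosylate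
Product: 10 3-C-[3-(PMB-oxy)prop-1-en-2-yl]-2,3-O-isopropylidene-5-O-tosyl-L-lyxofuranose (lactol)
Conditions: p-TsOH (cat.), acetone, rt
Reagents that add atoms: none
Why: Acid-catalysed acetal migration under thermodynamic control. In 9, O1, O2, O3 and C5 are all on one face; moving the ketal to the cis O2/O3 pair relieves this crowding, as is usual for lyxo-configured furanoses. The free lactol is the latent C9 aldehyde, with O8/O7 protected.

Step 9
Reactants: 11 γ-valerolactone (racemic)
Product: 12 5-methyltetrahydrofuran-2-ol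
Conditions: DIBAL-H, CH2Cl2, −78 °C; aq. Rochelle salt
Reagents that add atoms: none
Why: Partial reduction of a lactone to the lactol at low temperature.

Step 10
Reactants: 12 5-methyltetrahydrofuran-2-ol
Product: 13 (Z)-6-iodohept-5-en-2-ol
Conditions: EtPPh3I, n-BuLi, THF, 0 °C; I2, −78 °C; NaHMDS, −20 °C; then 12, −78 °C → rt
Reagents that add atoms: ethyltriphenylphosphonium iodide, CC[P+](c1ccccc1)(c1ccccc1)c1ccccc1.[I-]; iodine, II
Why: Wittig iodo-olefination (Zhao variant) of the hydroxy aldehyde in equilibrium with the lactol; the α-iodo ylide gives the (Z)-2-iodo-2-alkene, which fixes the later C10=C1 geometry (iodine marks the position of C9, cis to C2).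

Step 11
Reactants: 13 (Z)-6-iodohept-5-en-2-ol
Product: 14 (Z)-6-chloro-2-iodohept-2-ene
Conditions: PPh3, N-chlorosuccinimide, THF, 0 °C → rt
Reagents that add atoms: N-chlorosuccinimide, O=C1CCC(=O)N1Cl
Why: Appel-type chlorination (SN2 on the alkoxyphosphonium). A secondary chloride survives the later lithiation; C4 is a mixed centre that is erased in step 17.

Step 12
Reactants: 14 (Z)-6-chloro-2-iodohept-2-ene; 10 lactol tosylate
Product: 16 C5–C6 epoxy C9 alcohol, via tosyl diol 15 (not isolated)
Conditions: 14, t-BuLi (2 equiv), Et2O, −78 °C; 10 + LiHMDS (1 equiv), THF, −78 °C, combine, → −20 °C; MeOH; K2CO3, 0 °C → rt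
Reagents that add atoms: none
Why: I–Li exchange with retention of the Z geometry, then addition to the aldehyde form of the lithium lactolate; this makes C9–C10 (the C9 epimer ratio is immaterial). The liberated O6 then displaces the neighbouring primary tosylate (Williamson epoxide closure, 3-exo-tet), with C6 unchanged because its C–O bond is not broken.

Step 13
Reactants: 16 epoxy alcohol
Product: 17 C9 TBS ether of 16
Conditions: TBSCl, imidazole, DMAP (cat.), DMF, rt
Reagents that add atoms: tert-butyl(chloro)dimethylsilane, CC(C)(C)[Si](C)(C)Cl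
Why: Silylation under non-alkoxide conditions. It keeps O9 from opening the epoxide (5-exo) and later from competing with O6 in the lactonisation.

Step 14
Reactants: 17 epoxy chloride TBS ether
Product: 19 eleven-membered cyclic sulfide, via sodium thiolate 18 (not isolated)
Conditions: Na2S·9H2O (1.05 equiv), DMF, 0 °C → rt; then dilution to 2 mM, NaI (cat.), 60 °C
Reagents that add atoms: sodium sulfide, [Na+].[Na+].[S-2]
Why: Sulfide opens the terminal epoxide at the primary C5 and frees the C6–OH. The resulting thiolate closes the eleven-membered ring by intramolecular SN2 at the C4 chloride (iodide catalysis, high dilution). Inversion at C4 is irrelevant.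

Step 15
Reactants: 19 cyclic sulfide with free C6–OH
Product: 20 C6 PMB ether of 19
Conditions: NaH, PMBCl, Bu4NI (cat.), DMF, 0 °C → rt
Reagents that add atoms: 4-methoxybenzyl chloride, COc1ccc(CCl)cc1
Why: Williamson etherification at the sulfide stage, where the alkoxide cannot undergo retro-addition. An ether at O6 is a poor leaving group in the key step and comes off together with the C12 PMB group.

Step 16
Reactants: 20 cyclic sulfide
Product: 21 eleven-membered cyclic sulfone
Conditions: H2O2 (30%), (NH4)6Mo7O24·4H2O (cat.), EtOH, 0 °C → rt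
Reagents that add atoms: hydrogen peroxide, OO
Why: Molybdate-catalysed S-oxidation, which takes sulfides to sulfones without epoxidising the trisubstituted and 1,1-disubstituted olefins; no free allylic alcohol is present.

Step 17
Reactants: 21 eleven-membered cyclic sulfone
Product: 24 (1(10)Z,4Z)-cyclodecadiene, via α-bromosulfone 22 (not isolated), via episulfone 23 (not isolated)
Conditions: KOH/Al2O3, CBr2F2, t-BuOH/CH2Cl2, 0 °C → rt
Reagents that add atoms: none
Why: Ramberg–Bäcklund reaction used as a ring contraction (a known reaction type for medium-ring and carbohydrate sulfones): KOH on alumina deprotonates the more acidic C5–H2 of 21 and the carbanion is brominated by CBr2F2 to give 22. Deprotonation at the α′ carbon C4 then displaces bromide in a W-shaped intramolecular SN2 (3-exo-tet); this closes the thiirane 1,1-dioxide 23 and contracts the eleven-membered thiacycle to the ten-membered carbocycle. 23 loses SO2 stereospecifically, so the olefin geometry is that of the episulfone. No stereocentre is created; the stereochemical element is the C4=C5 geometry, and Z (C3 and C6 cis) is expected because only the cis-fused episulfone is readily reached on a ten-membered ring that already holds the Z C1=C10 olefin and the fused dioxolane, in line with the kinetic cis preference of the reaction under hydroxide conditions. The step needs 1,3-closure to win over β-elimination of the C6 oxygen from the C5 carbanion; the PMB alkoxide is a poor nucleofuge, and β-alkoxy sulfones of sugars tolerate these conditions. The olefins, acetonide, silyl and PMB ethers should survive the mild heterogeneous base at 0 °C, and both C4 epimers of 21 converge because C4 becomes sp2.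

Step 18
Reactants: 24 bis-PMB ether
Product: 25 C6,C12-diol
Conditions: DDQ, CH2Cl2/pH 7 buffer, 0 °C → rt
Reagents that add atoms: none
Why: Oxidative cleavage of both PMB ethers; TBS ether, acetonide and the isolated olefins are inert to DDQ.

Step 19
Reactants: 25 C6,C12-diol
Product: 27 6,12-olide, via lactol 26 (not isolated)
Conditions: TEMPO (cat.), PhI(OAc)2, CH2Cl2, rt
Reagents that add atoms: none
Why: TEMPO oxidative lactonisation: the primary allylic alcohol is oxidised first, the aldehyde is trapped by the cis-disposed C6–OH as the five-membered lactol, and this is oxidised to the α-methylene lactone. O9 is silylated and O7/O8 are tied, so only O6 can close; the C6 and C7 configurations are untouched.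

Step 20
Reactants: 27 lactone acetonide TBS ether
Product: 28 7,8,9-triol lactone
Conditions: TFA/THF/H2O (1:4:1), 0 °C → rt
Reagents that add atoms: none
Why: Acidic hydrolysis of the allylic TBS ether and the acetonide in one operation; the allylic oxygens at C6 and C9 lower the nucleophilicity of both ring olefins toward acid-triggered transannular reactions.

Step 21
Reactants: 28 7,8,9-triol lactone
Product: 29 7,8-dihydroxy-9-oxo lactone
Conditions: MnO2 (activated), CH2Cl2, rt
Reagents that add atoms: none
Why: MnO2 oxidises only the allylic C9–OH (the C8–OH is not allylic, the C7–OH is tertiary), giving the Z-enone, whose geometry is locked by the ring; this removes the mixed C9 centre.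

Step 22
Reactants: 29 7,8-dihydroxy-9-oxo lactone
Product: 30 target
Conditions: angelic acid, 2,4,6-trichlorobenzoyl chloride, Et3N, toluene, rt; then 29, 80 °C
Reagents that add atoms: angelic acid, C/C=C(/C)C(O)=O
Why: Yamaguchi-type esterification through the mixed anhydride without DMAP, the usual way to keep the Z geometry of angelates; only the secondary C8–OH is acylated, the tertiary C7–OH is not.

## Compound list

1 | L-arabinose (aldehydo form drawn) | O=C[C@H](O)[C@@H](O)[C@@H](O)CO | starting material
2 | 5-O-tert-butyldiphenylsilyl-L-arabinofuranose (anomer mixture) | OC1O[C@@H](CO[Si](c2ccccc2)(c2ccccc2)C(C)(C)C)[C@H](O)[C@H]1O | intermediate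
3 | 5-O-TBDPS-1,2-O-isopropylidene-β-L-arabinofuranose | CC1(C)O[C@H]2[C@@H](O1)O[C@@H](CO[Si](c3ccccc3)(c3ccccc3)C(C)(C)C)[C@@H]2O | intermediate
4 | 5-O-TBDPS-1,2-O-isopropylidene-β-L-threo-pentofuranos-3-ulose | CC1(C)O[C@H]2[C@@H](O1)O[C@@H](CO[Si](c3ccccc3)(c3ccccc3)C(C)(C)C)C2=O | intermediate
5 | 2-bromoprop-2-en-1-ol | OCC(Br)=C | starting material
6 | 2-bromoallyl 4-methoxybenzyl ether | C=C(Br)COCc1ccc(OC)cc1 | intermediate
7 | 3-C-[3-(4-methoxybenzyloxy)prop-1-en-2-yl]-5-O-TBDPS-1,2-O-isopropylidene-β-L-lyxofuranose (3-OH cis to the acetonide) | CC1(C)O[C@H]2[C@@H](O1)O[C@@H](CO[Si](c3ccccc3)(c3ccccc3)C(C)(C)C)[C@]2(O)C(=C)COCc1ccc(OC)cc1 | intermediate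
8 | 3-C-[3-(PMB-oxy)prop-1-en-2-yl]-1,2-O-isopropylidene-β-L-lyxofuranose (3,5-diol) | CC1(C)O[C@H]2[C@@H](O1)O[C@@H](CO)[C@]2(O)C(=C)COCc1ccc(OC)cc1 | intermediate
9 | 5-O-tosylate of 8 | CC1(C)O[C@H]2[C@@H](O1)O[C@@H](COS(=O)(=O)c3ccc(C)cc3)[C@]2(O)C(=C)COCc1ccc(OC)cc1 | intermediate
10 | 3-C-[3-(PMB-oxy)prop-1-en-2-yl]-2,3-O-isopropylidene-5-O-tosyl-L-lyxofuranose (lactol, anomer mixture) | OC1O[C@@H](COS(=O)(=O)c2ccc(C)cc2)[C@@]2(C(=C)COCc3ccc(OC)cc3)OC(C)(C)O[C@@H]12 | intermediate
11 | γ-valerolactone (racemic) | CC1CCC(=O)O1 | starting material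
12 | 5-methyltetrahydrofuran-2-ol | CC1CCC(O)O1 | intermediate
13 | (Z)-6-iodohept-5-en-2-ol | C/C(I)=C/CCC(C)O | intermediate
14 | (Z)-6-chloro-2-iodohept-2-ene | C/C(I)=C/CCC(C)Cl | intermediate
15 | open-chain tosyl diol: C9 and C6 carbinols, C5 tosylate, 7,8-O-isopropylidene, C4 chloride, (1(10)Z) | C/C(=C/CCC(C)Cl)C(O)[C@@H]1OC(C)(C)O[C@]1(C(=C)COCc2ccc(OC)cc2)[C@@H](O)COS(=O)(=O)c2ccc(C)cc2 | intermediate
16 | C5–C6 epoxide of the open chain with free C9–OH | C/C(=C/CCC(C)Cl)C(O)[C@@H]1OC(C)(C)O[C@]1(C(=C)COCc2ccc(OC)cc2)[C@@H]1CO1 | intermediate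
17 | C9 TBS ether of 16 | C/C(=C/CCC(C)Cl)C(O[Si](C)(C)C(C)(C)C)[C@@H]1OC(C)(C)O[C@]1(C(=C)COCc2ccc(OC)cc2)[C@@H]1CO1 | intermediate
18 | sodium C5-thiolate with free C6–OH (open chain, C4 chloride) | C/C(=C/CCC(C)Cl)C(O[Si](C)(C)C(C)(C)C)[C@@H]1OC(C)(C)O[C@]1(C(=C)COCc2ccc(OC)cc2)[C@@H](O)C[S-].[Na+] | intermediate
19 | eleven-membered cyclic sulfide (S between C4 and C5): 6-hydroxy, 7,8-O-isopropylidene, 9-O-TBS, 7-[3-(PMB-oxy)prop-1-en-2-yl], (1(10)Z) | C/C1=C/CCC(C)SC[C@H](O)[C@@]2(C(=C)COCc3ccc(OC)cc3)OC(C)(C)O[C@H]2C1O[Si](C)(C)C(C)(C)C | intermediate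
20 | 6-O-PMB ether of 19 | C/C1=C/CCC(C)SC[C@H](OCc3ccc(OC)cc3)[C@@]2(C(=C)COCc3ccc(OC)cc3)OC(C)(C)O[C@H]2C1O[Si](C)(C)C(C)(C)C | intermediate
21 | eleven-membered cyclic sulfone (S-dioxide of 20) | C/C1=C/CCC(C)S(=O)(=O)C[C@H](OCc3ccc(OC)cc3)[C@@]2(C(=C)COCc3ccc(OC)cc3)OC(C)(C)O[C@H]2C1O[Si](C)(C)C(C)(C)C | intermediate
22 | α-bromosulfone (bromine on C5) | C/C1=C/CCC(C)S(=O)(=O)C(Br)[C@H](OCc3ccc(OC)cc3)[C@@]2(C(=C)COCc3ccc(OC)cc3)OC(C)(C)O[C@H]2C1O[Si](C)(C)C(C)(C)C | intermediate
23 | cis-fused episulfone (thiirane 1,1-dioxide across C4–C5 of the ten-membered ring) | C/C1=C/CCC2(C)C(S2(=O)=O)[C@H](OCc3ccc(OC)cc3)[C@@]4(C(=C)COCc3ccc(OC)cc3)OC(C)(C)O[C@H]4C1O[Si](C)(C)C(C)(C)C | intermediate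
24 | (1(10)Z,4Z)-cyclodeca-1(10),4-diene: 6-O-PMB, 7,8-O-isopropylidene, 9-O-TBS, 7-[3-(PMB-oxy)prop-1-en-2-yl] | C/C1=C/CC/C(C)=C\[C@H](OCc3ccc(OC)cc3)[C@@]2(C(=C)COCc3ccc(OC)cc3)OC(C)(C)O[C@H]2C1O[Si](C)(C)C(C)(C)C | intermediate
25 | C6,C12-diol of 24 | C/C1=C/CC/C(C)=C\[C@H](O)[C@@]2(C(=C)CO)OC(C)(C)O[C@H]2C1O[Si](C)(C)C(C)(C)C | intermediate
26 | 6,12-lactol (cis-fused α-methylene lactol) | C/C1=C/CC/C(C)=C\[C@@H]2OC(O)C(=C)[C@@]23OC(C)(C)O[C@H]3C1O[Si](C)(C)C(C)(C)C | intermediate
27 | 7,8-O-isopropylidene-9-O-TBS-germacra-1(10)Z,4Z,11(13)-trien-6,12-olide | C/C1=C/CC/C(C)=C\[C@@H]2OC(=O)C(=C)[C@@]23OC(C)(C)O[C@H]3C1O[Si](C)(C)C(C)(C)C | intermediate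
28 | 7,8,9-trihydroxy-germacra-1(10)Z,4Z,11(13)-trien-6,12-olide (C9 epimers) | C/C1=C/CC/C(C)=C\[C@@H]2OC(=O)C(=C)[C@]2(O)[C@@H](O)C1O | intermediate
29 | (6S,7S,8R)-7,8-dihydroxy-9-oxo-germacra-1(10)Z,4Z,11(13)-trien-6,12-olide | C/C1=C/CC/C(C)=C\[C@@H]2OC(=O)C(=C)[C@]2(O)[C@@H](O)C1=O | intermediate
30 | (6S,7R,8R)-8-angeloyloxy-7-hydroxy-9-oxo-germacra-1(10)Z,4Z,11(13)-trien-6,12-olide (CNP0276177.1) | C=C1C(=O)O[C@H]2/C=C(/C)CC/C=C(/C)C(=O)[C@H](OC(=O)/C(C)=C\C)[C@@]12O | target

Total: 22 steps. Longest linear sequence: 18 steps (1–3, 5–8, 12–22, from 1).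

## Least certain steps

Step 17 (key step). The C5 carbanion may expel the C6 p-methoxybenzyloxy group (E1cB) instead of waiting for 1,3-closure. A second bromination may precede closure. The episulfone may epimerise under base, which would erode the Z selectivity. Difluorocarbene may add to the C1=C10 olefin. Fallback (sets out from 10, returns at 25): the iodo-olefination of step 10 applied to 4-methylpent-4-enal gives (Z)-2-iodo-6-methylhepta-2,6-diene F1. Its vinyllithium adds to 10 as in step 12 to give the isopropenyl epoxy alcohol F2, which is silylated as in step 13 to the TBS ether F3. Dimethylsulfonium methylide (Me3SI, n-BuLi) converts the terminal epoxide into the one-carbon-homologated allylic alcohol F4 (C6–OH, vinyl C5). Ring-closing metathesis (Grubbs II, toluene, high dilution) between the C5 vinyl and the C4 isopropenyl groups closes C4=C5 directly to the macrocyclic alcohol F5. DDQ removes the remaining PMB group and gives 25.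

Step 14. Thiolate attack on a second molecule may lead to oligomers. Substitution at the secondary chloride may be slow and give way to elimination. A second sulfide may add before ring closure. Fallback (sets out from 13 and 10, returns at 19): Mitsunobu reaction of 13 with thioacetic acid gives the thioacetate F6. K2CO3/MeOH in the presence of 10 frees the thiolate, which displaces the primary tosylate to give the sulfide lactol F7. An intramolecular Nozaki–Hiyama–Kishi reaction (CrCl2, NiCl2 cat., DMSO/THF, high dilution) then closes the ring at C9–C10 to the macrocyclic sulfide diol F8. Selective silylation of the less hindered allylic C9–OH (TBSCl, imidazole) gives 19.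

Step 5. The basic vinyllithium may enolise the ulose, which would cause β-elimination toward C5 or epimerisation at C2/C4. Facial selectivity may be incomplete. Fallback (sets out from 4, returns at 7): the less basic cerium reagent from commercial isopropenylmagnesium bromide (CeCl3, THF, −78 °C) gives the isopropenyl carbinol F9. SeO2 (cat.)/t-BuOOH oxidises its only allylic methyl to the allylic diol F10. PMB trichloroacetimidate with CSA (cat.) protects the primary hydroxyl to give 7.

Step 22. The angeloyl unit may isomerise to the tigloyl unit during the hot acylation. The base may induce retro-aldol cleavage at C7–C8 or epimerisation at C8. Fallback (sets out from 29, returns at 30): esterification of 29 with 2-[bis(2,2,2-trifluoroethoxy)phosphoryl]propanoic acid (DCC, DMAP cat., 0 °C) gives the phosphonate ester F11. Still–Gennari olefination with acetaldehyde (KHMDS, 18-crown-6, THF, −78 °C) builds the Z-2-methylbut-2-enoate in place and gives 30.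

## Further compounds

F1 | step 17 | (Z)-2-iodo-6-methylhepta-2,6-diene | C/C(I)=C/CCC(C)=C
F2 | step 17 | isopropenyl analogue of 16 (C5–C6 epoxide, free C9–OH) | C/C(=C/CCC(C)=C)C(O)[C@@H]1OC(C)(C)O[C@]1(C(=C)COCc2ccc(OC)cc2)[C@@H]1CO1
F3 | step 17 | C9 TBS ether of F2 | C/C(=C/CCC(C)=C)C(O[Si](C)(C)C(C)(C)C)[C@@H]1OC(C)(C)O[C@]1(C(=C)COCc2ccc(OC)cc2)[C@@H]1CO1
F4 | step 17 | C6 allylic alcohol with C5 vinyl and C4 isopropenyl groups | C/C(=C/CCC(C)=C)C(O[Si](C)(C)C(C)(C)C)[C@@H]1OC(C)(C)O[C@]1(C(=C)COCc2ccc(OC)cc2)[C@@H](O)C=C
F5 | step 17 | (1(10)Z,4Z)-cyclodecadiene with free C6–OH, 12-O-PMB, 9-O-TBS, 7,8-O-isopropylidene | C/C1=C/CC/C(C)=C\[C@H](O)[C@@]2(C(=C)COCc3ccc(OC)cc3)OC(C)(C)O[C@H]2C1O[Si](C)(C)C(C)(C)C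
F6 | step 14 | S-[(Z)-6-iodohept-5-en-2-yl] ethanethioate | C/C(I)=C/CCC(C)SC(C)=O
F7 | step 14 | 5-S-[(Z)-6-iodohept-5-en-2-yl]-5-thio lactol (2,3-O-isopropylidene, 3-C-branched L-lyxofuranose) | OC1O[C@@H](CSC(C)CC/C=C(/C)I)[C@@]2(C(=C)COCc3ccc(OC)cc3)OC(C)(C)O[C@@H]12
F8 | step 14 | eleven-membered cyclic sulfide 6,9-diol | C/C1=C/CCC(C)SC[C@H](O)[C@@]2(C(=C)COCc3ccc(OC)cc3)OC(C)(C)O[C@H]2C1O
F9 | step 5 | 3-C-isopropenyl-5-O-TBDPS-1,2-O-isopropylidene-β-L-lyxofuranose | CC1(C)O[C@H]2[C@@H](O1)O[C@@H](CO[Si](c3ccccc3)(c3ccccc3)C(C)(C)C)[C@]2(O)C(C)=C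
F10 | step 5 | 3-C-(3-hydroxyprop-1-en-2-yl)-5-O-TBDPS-1,2-O-isopropylidene-β-L-lyxofuranose | CC1(C)O[C@H]2[C@@H](O1)O[C@@H](CO[Si](c3ccccc3)(c3ccccc3)C(C)(C)C)[C@]2(O)C(=C)CO
F11 | step 22 | 8-O-{2-[bis(2,2,2-trifluoroethoxy)phosphoryl]propanoyl} ester of 29 | C/C1=C/CC/C(C)=C\[C@@H]2OC(=O)C(=C)[C@]2(O)[C@@H](OC(=O)C(C)P(=O)(OCC(F)(F)F)OCC(F)(F)F)C1=O
A1 | alternative 1 | seco iodo-aldehyde: C9 aldehyde, (Z)-C10 vinyl iodide, (4Z)-olefin, 6-O-PMB, 7,8-O-isopropylidene, 12-O-PMB | C/C(I)=C/CC/C(C)=C\[C@H](OCc1ccc(OC)cc1)[C@@]1(C(=C)COCc2ccc(OC)cc2)OC(C)(C)O[C@H]1C=O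
A2 | alternative 1 | macrocyclic C9 alcohol from the Nozaki–Hiyama–Kishi closure | C/C1=C/CC/C(C)=C\[C@H](OCc3ccc(OC)cc3)[C@@]2(C(=C)COCc3ccc(OC)cc3)OC(C)(C)O[C@H]2C1O
A3 | alternative 2 | cis-fused decalin hydroxy mesylate (C9–OH cis to the C4 methyl, C5–OMs trans to it, 6,12-olide, 7,8-O-isopropylidene) | CC1=CCC[C@@]2(C)[C@@H](OS(C)(=O)=O)[C@@H]3OC(=O)C(=C)[C@]3(O4)[C@@H](OC4(C)C)[C@@]12O
A4 | alternative 2 | 7,8-O-isopropylidene-9-oxo-germacra-1(10)Z,4Z,11(13)-trien-6,12-olide | C/C1=C/CC/C(C)=C\[C@@H]2OC(=O)C(=C)[C@@]23OC(C)(C)O[C@H]3C1=O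
A5 | alternative 3 | (2Z,6Z)-2,6-dimethylcycloocta-2,6-dien-1-one | C/C1=C/CC/C(C)=C\CC1=O
A6 | alternative 3 | (2Z,6Z)-2,6-dimethyl-1-vinylcycloocta-2,6-dien-1-ol | C/C1=C/CC/C(C)=C\CC1(O)C=C
A7 | alternative 3 | (2Z,6Z)-2,6-dimethylcyclodeca-2,6-dien-1-one | C/C1=C/CC/C(C)=C\CCCC1=O
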